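Ring A of the abietane half is closed by a strain-release (3+3) annulation. A donor–acceptor cyclopropane made of C10, C1 and C2 is opened at its quaternary benzylic carbon C10 by the C5 enol of the C6 ketone, and the malonate released at C2 adds to the C3 aldehyde: one operation forms C5–C10 and C2–C3, closing rings B and A. It exploits the aryl-stabilised C10 on aromatic ring C and the 1,3-related nucleophilic C5 and electrophilic C3 flanking the gem-dimethyl carbon C4. The precursor is an aryl cyclopropane-1,1-diester with a keto aldehyde side chain. Ketone α-arylation and a Mitsunobu closure then add the naphthofuran.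

Key step: step 8

Assumption: the diterpenoid half is numbered as an abietane (C1–C20; ring A C1–C5/C10, ring B C5–C10, aromatic ring C C8–C14), and compounds 1, 5, 6, 17 and 24 are taken as purchasable.

Step 1
Reactants: 1 1-(4-bromo-3-methoxyphenyl)ethan-1-one
Product: 2 1-[3-methoxy-4-(propan-2-yl)phenyl]ethan-1-one
Conditions: i-PrZnBr, Pd(OAc)2 (2 mol %), CPhos (4 mol %), THF/toluene, rt
Reagents that add atoms: isopropylzinc bromide CC(C)[Zn]Br
Why: Negishi coupling; CPhos-ligated palladium should couple the secondary alkylzinc without isomerisation to the n-propyl product, and the ketone tolerates the organozinc.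

Step 2
Reactants: 2 1-[3-methoxy-4-(propan-2-yl)phenyl]ethan-1-one
Product: 3 1-[2-bromo-5-methoxy-4-(propan-2-yl)phenyl]ethan-1-one
Conditions: NBS, MeCN, rt
Reagents that add atoms: N-bromosuccinimide O=C1CCC(=O)N1Br
Why: Electrophilic aromatic bromination para to the methoxy group; the other activated position lies between two substituents.

Step 3
Reactants: 3 1-[2-bromo-5-methoxy-4-(propan-2-yl)phenyl]ethan-1-one
Product: 4 1-bromo-4-methoxy-5-(propan-2-yl)-2-(prop-1-en-2-yl)benzene
Conditions: Ph3PCH3Br, KOt-Bu, THF, 0 °C to rt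
Reagents that add atoms: methylidenetriphenylphosphorane C=P(c1ccccc1)(c1ccccc1)c1ccccc1
Why: Wittig methylenation turns the acetyl group into the α-methylstyrene unit needed for cyclopropanation.

Step 4
Reactants: 5 3-methylbut-2-en-1-ol; 6 2-methoxyprop-1-ene
Product: 8 4,4-dimethylhex-5-en-2-one, via allyl vinyl ether 7 (not isolated)
Conditions: pyridinium p-toluenesulfonate (cat.), xylene, 130 °C, sealed tube
Reagents that add atoms: none
Why: Saucy–Marbet Claisen rearrangement; acid-catalysed ether exchange gives the allyl vinyl ether, whose [3,3]-sigmatropic shift forms the gem-dimethyl quaternary carbon and the terminal vinyl group.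

Step 5
Reactants: 4 1-bromo-4-methoxy-5-(propan-2-yl)-2-(prop-1-en-2-yl)benzene; 8 4,4-dimethylhex-5-en-2-one
Product: 9 1-[4-methoxy-5-(propan-2-yl)-2-(prop-1-en-2-yl)phenyl]-4,4-dimethylhex-5-en-2-one
Conditions: Pd2(dba)3 (1 mol %), XPhos (3 mol %), NaOt-Bu, toluene, 70 °C
Reagents that add atoms: none
Why: Palladium-catalysed ketone α-arylation (Buchwald–Hartwig type); the methyl group reacts because the methylene is neopentyl-like, and the ortho substituent should prevent diarylation.

Step 6
Reactants: 9 1-[4-methoxy-5-(propan-2-yl)-2-(prop-1-en-2-yl)phenyl]-4,4-dimethylhex-5-en-2-one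
Product: 10 dimethyl (2S)-2-[2-(4,4-dimethyl-2-oxohex-5-en-1-yl)-5-methoxy-4-(propan-2-yl)phenyl]-2-methylcyclopropane-1,1-dicarboxylate
Conditions: PhI=C(CO2Me)2, [Cu(MeCN)4]PF6 (5 mol %), chiral bis(oxazoline) ligand (6 mol %, enantiomer chosen for the (S)-product), 4 Å MS, CH2Cl2, 0 °C
Reagents that add atoms: dimethyl 2-(phenyl-λ3-iodanylidene)propanedioate COC(=O)[C-]([I+]c1ccccc1)C(=O)OC
Why: Copper-carbenoid cyclopropanation with a malonate iodonium ylide; the electron-rich 1,1-disubstituted styrene should react before the hindered vinyl group, and the chiral bis(oxazoline)–copper complex differentiates its faces, setting the quaternary stereocentre that becomes C10.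

Step 7
Reactants: 10 dimethyl (2S)-2-[2-(4,4-dimethyl-2-oxohex-5-en-1-yl)-5-methoxy-4-(propan-2-yl)phenyl]-2-methylcyclopropane-1,1-dicarboxylate
Product: 12 dimethyl (2S)-2-[2-(4,4-dimethyl-2,5-dioxopentyl)-5-methoxy-4-(propan-2-yl)phenyl]-2-methylcyclopropane-1,1-dicarboxylate, via ozonide 11 (not isolated)
Conditions: O3, CH2Cl2, −78 °C; then Me2S, −78 °C to rt
Reagents that add atoms: ozone [O-][O+]=O
Why: Ozonolysis with reductive work-up; the vinyl group is the only alkene left and should react much faster than the arene at −78 °C.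

Step 8
Reactants: 12 dimethyl (2S)-2-[2-(4,4-dimethyl-2,5-dioxopentyl)-5-methoxy-4-(propan-2-yl)phenyl]-2-methylcyclopropane-1,1-dicarboxylate
Product: 14 dimethyl 3β-hydroxy-12-methoxy-6-oxo-5α-abieta-8,11,13-triene-2,2-dicarboxylate, via seco-malonate 13 (not isolated)
Conditions: Sc(OTf)3 (20 mol %), 4 Å MS, CH2Cl2 (0.005 M), 0 °C to rt
Reagents that add atoms: none
Why: Proposed new method: Sc(OTf)3 chelates the geminal diester and polarises the C10–C2 bond of the donor–acceptor cyclopropane; the C5 enol of the C6 ketone displaces C2 at the quaternary benzylic carbon C10 (6-exo-tet, ring B), and the scandium malonate enolate released at C2 then adds to the tethered C3 aldehyde (6-exo-trig aldol, ring A), so strain release in the first bond formation creates the nucleophile for the second. The closest known reaction types are the Lewis-acid ring opening of 2-arylcyclopropane-1,1-diesters by enol-type carbon nucleophiles and their stereospecific formal (3+2) and (3+3) annulations with aldehydes, in which the malonate also ends on a carbonyl carbon. C10 is controlled by the cyclopropane stereocentre through SN2-like inversion in a tight ion pair; C5 lies α to the C6 ketone and should settle as the trans-fused 5α-H epimer; C3 should carry the equatorial 3β-hydroxyl of a chair aldol transition state, although this centre is erased in step 9. The step needs C5 rather than C7 to attack C10 and the malonate to add to the aldehyde rather than to the C6 ketone: the C7 enol cannot reach C10 (a four-membered ring would result) and its aldol addition to the aldehyde is reversible, the bridged adduct with the ketone is strained and reversible, and high dilution disfavours intermolecular aldehyde–cyclopropane annulation.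

Step 9
Reactants: 14 dimethyl 3β-hydroxy-12-methoxy-6-oxo-5α-abieta-8,11,13-triene-2,2-dicarboxylate
Product: 15 dimethyl 12-methoxy-3,6-dioxo-5α-abieta-8,11,13-triene-2,2-dicarboxylate
Conditions: Dess–Martin periodinane, NaHCO3, CH2Cl2, rt
Reagents that add atoms: none
Why: Dess–Martin oxidation of the secondary alcohol gives the acylmalonate, which removes the C3 stereocentre and prepares the decarboxylation.

Step 10
Reactants: 15 dimethyl 12-methoxy-3,6-dioxo-5α-abieta-8,11,13-triene-2,2-dicarboxylate
Product: 16 12-methoxy-5α-abieta-8,11,13-triene-3,6-dione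
Conditions: LiCl, DMSO, H2O, 150 °C
Reagents that add atoms: none
Why: Krapcho dealkoxycarbonylation twice (acylmalonate to β-keto ester to ketone); the hot neutral conditions should also equilibrate C5 to the trans-fused epimer.

Step 11
Reactants: 17 6-methoxy-3,4-dihydronaphthalen-1(2H)-one
Product: 18 5-bromo-6-methoxy-3,4-dihydronaphthalen-1(2H)-one
Conditions: NBS, MeCN, rt
Reagents that add atoms: N-bromosuccinimide O=C1CCC(=O)N1Br
Why: Electrophilic aromatic bromination ortho to the methoxy group; attack at C5 next to the ring methylene should predominate over C7, and the minor isomer is removed by crystallisation.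

Step 12
Reactants: 18 5-bromo-6-methoxy-3,4-dihydronaphthalen-1(2H)-one
Product: 19 6-methoxy-5-(propan-2-yl)-3,4-dihydronaphthalen-1(2H)-one
Conditions: i-PrZnBr, Pd(OAc)2 (2 mol %), CPhos (4 mol %), THF/toluene, rt
Reagents that add atoms: isopropylzinc bromide CC(C)[Zn]Br
Why: Negishi coupling of the hindered ortho-methoxy aryl bromide with a secondary alkylzinc; the enolisable ketone is tolerated.

Step 13
Reactants: 19 6-methoxy-5-(propan-2-yl)-3,4-dihydronaphthalen-1(2H)-one
Product: 21 6-methoxy-2-methyl-5-(propan-2-yl)-3,4-dihydronaphthalen-1(2H)-one (racemic), via lithium enolate 20 (not isolated)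
Conditions: LiN(i-Pr)2, THF, −78 °C; then MeI, −78 to 0 °C
Reagents that add atoms: iodomethane CI
Why: Kinetic enolate formation and SN2 methylation at C2; the stereocentre formed is removed in the next step.

Step 14
Reactants: 21 6-methoxy-2-methyl-5-(propan-2-yl)-3,4-dihydronaphthalen-1(2H)-one
Product: 22 6-methoxy-2-methyl-5-(propan-2-yl)naphthalen-1-ol
Conditions: Pd(TFA)2 (5 mol %), 2-(dimethylamino)pyridine (10 mol %), TsOH (20 mol %), O2 (1 atm), DMSO, 80 °C
Reagents that add atoms: none
Why: Palladium-catalysed aerobic dehydrogenation (Stahl type); α-palladation and β-hydride elimination give the dienone, which tautomerises to the 1-naphthol.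

Step 15
Reactants: 22 6-methoxy-2-methyl-5-(propan-2-yl)naphthalen-1-ol
Product: 23 6-methoxy-2-methyl-5-(propan-2-yl)naphthalen-1-yl trifluoromethanesulfonate
Conditions: Tf2O, pyridine, CH2Cl2, 0 °C
Reagents that add atoms: trifluoromethanesulfonic anhydride O=S(=O)(OS(=O)(=O)C(F)(F)F)C(F)(F)F
Why: O-Sulfonylation of the naphthol gives the aryl triflate for cross-coupling.

Step 16
Reactants: 23 6-methoxy-2-methyl-5-(propan-2-yl)naphthalen-1-yl trifluoromethanesulfonate; 24 4-methylpent-1-en-3-ol
Product: 25 1-[6-methoxy-2-methyl-5-(propan-2-yl)naphthalen-1-yl]-4-methylpentan-3-one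
Conditions: Pd(OAc)2 (5 mol %), LiCl, Et3N, DMF, 90 °C
Reagents that add atoms: none
Why: Mizoroki–Heck reaction with an allylic alcohol; arylation at the terminal carbon is followed by β-hydride elimination towards the carbinol carbon and tautomerisation, giving the saturated ketone directly.

Step 17
Reactants: 25 1-[6-methoxy-2-methyl-5-(propan-2-yl)naphthalen-1-yl]-4-methylpentan-3-one
Product: 26 2-{2-[6-methoxy-2-methyl-5-(propan-2-yl)naphthalen-1-yl]ethyl}-2-(propan-2-yl)-1,3-dioxolane
Conditions: ethylene glycol, TsOH (cat.), benzene, reflux, Dean–Stark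
Reagents that add atoms: ethane-1,2-diol OCCO
Why: Acid-catalysed ketalisation with azeotropic removal of water protects the ketone against the organolithium, hydride and thiolate reagents used later.

Step 18
Reactants: 26 2-{2-[6-methoxy-2-methyl-5-(propan-2-yl)naphthalen-1-yl]ethyl}-2-(propan-2-yl)-1,3-dioxolane
Product: 28 2-{2-[7-bromo-6-methoxy-2-methyl-5-(propan-2-yl)naphthalen-1-yl]ethyl}-2-(propan-2-yl)-1,3-dioxolane, via aryllithium 27 (not isolated)
Conditions: n-BuLi, TMEDA, Et2O, 0 °C; then BrCF2CF2Br, −78 °C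
Reagents that add atoms: 1,2-dibromo-1,1,2,2-tetrafluoroethane FC(F)(Br)C(F)(F)Br
Why: Directed ortho-metalation by the methoxy group at its only free ortho position (the other is blocked by isopropyl), then electrophilic bromination of the aryllithium.

Step 19
Reactants: 16 12-methoxy-5α-abieta-8,11,13-triene-3,6-dione; 28 2-{2-[7-bromo-6-methoxy-2-methyl-5-(propan-2-yl)naphthalen-1-yl]ethyl}-2-(propan-2-yl)-1,3-dioxolane
Product: 29 12-methoxy-7α-(3-methoxy-7-methyl-4-(propan-2-yl)-8-{2-[2-(propan-2-yl)-1,3-dioxolan-2-yl]ethyl}naphthalen-2-yl)-5α-abieta-8,11,13-triene-3,6-dione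
Conditions: Pd2(dba)3 (2.5 mol %), XPhos (10 mol %), K3PO4, toluene, 100 °C
Reagents that add atoms: none
Why: Palladium-catalysed ketone α-arylation; with the weak base only the benzylic C7–H next to the C6 ketone is acidic enough to react, and the epimerisable aryl group should settle pseudoaxial (7α), which avoids peri strain with H14.

Step 20
Reactants: 29 12-methoxy-7α-(3-methoxy-7-methyl-4-(propan-2-yl)-8-{2-[2-(propan-2-yl)-1,3-dioxolan-2-yl]ethyl}naphthalen-2-yl)-5α-abieta-8,11,13-triene-3,6-dione
Product: 30 the corresponding 3β,6β-diol (12-methoxy-7α-aryl-5α-abieta-8,11,13-triene-3β,6β-diol; aryl as in 29)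
Conditions: LiAlH4, THF, 0 °C to rt
Reagents that add atoms: none
Why: Hydride reduction under substrate control; attack on C3 should give the equatorial 3β-alcohol as usual for 4,4-dimethyl-3-ketones, and attack on C6 from the α-face, opposite the axial methyl groups on C4 and C10, should give the axial 6β-alcohol.

Step 21
Reactants: 30 the 3β,6β-diol
Product: 31 7α-(3-hydroxy-7-methyl-4-(propan-2-yl)-8-{2-[2-(propan-2-yl)-1,3-dioxolan-2-yl]ethyl}naphthalen-2-yl)-5α-abieta-8,11,13-triene-3β,6β,12-triol
Conditions: NaSEt, DMF, 130 °C; aqueous HCl work-up (pH 6)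
Reagents that add atoms: none
Why: SN2 demethylation of both aryl methyl ethers by ethanethiolate; the alcohols and the ketal are inert.

Step 22
Reactants: 31 the naphthol triol
Product: 32 the 1,3-dioxolane ketal of the target (6α-O,7α-C cis-fused dihydronaphthofuran)
Conditions: PPh3, DIAD, THF, 0 °C to rt
Reagents that add atoms: none
Why: Intramolecular Mitsunobu etherification; the naphthol oxygen displaces the activated 6β-hydroxyl with inversion (5-exo-tet), giving the cis-fused 6α-O/7α-aryl dihydrofuran, while the neopentyl 3β-hydroxyl should not react.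

Step 23
Reactants: 32 the 1,3-dioxolane ketal of the target
Product: 33 target compound (CNP0584944.1)
Conditions: 1 M HCl, THF, rt
Reagents that add atoms: water O
Why: Acid-catalysed hydrolysis of the dioxolane releases the isopropyl ketone without affecting the phenol, the secondary alcohol or the cyclic aryl ether.

Compound list
1 | 1-(4-bromo-3-methoxyphenyl)ethan-1-one | CC(=O)c1ccc(Br)c(OC)c1 | starting material
2 | 1-[3-methoxy-4-(propan-2-yl)phenyl]ethan-1-one | CC(=O)c1ccc(C(C)C)c(OC)c1 | intermediate
3 | 1-[2-bromo-5-methoxy-4-(propan-2-yl)phenyl]ethan-1-one | CC(=O)c1cc(OC)c(C(C)C)cc1Br | intermediate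
4 | 1-bromo-4-methoxy-5-(propan-2-yl)-2-(prop-1-en-2-yl)benzene | C=C(C)c1cc(OC)c(C(C)C)cc1Br | intermediate
5 | 3-methylbut-2-en-1-ol | CC(C)=CCO | starting material
6 | 2-methoxyprop-1-ene | COC(C)=C | starting material
7 | 3-methylbut-2-en-1-yl prop-1-en-2-yl ether (not isolated) | C=C(C)OCC=C(C)C | intermediate
8 | 4,4-dimethylhex-5-en-2-one | CC(=O)CC(C)(C)C=C | intermediate
9 | 1-[4-methoxy-5-(propan-2-yl)-2-(prop-1-en-2-yl)phenyl]-4,4-dimethylhex-5-en-2-one | C=CC(C)(C)CC(=O)Cc1cc(C(C)C)c(OC)cc1C(C)=C | intermediate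
10 | dimethyl (2S)-2-[2-(4,4-dimethyl-2-oxohex-5-en-1-yl)-5-methoxy-4-(propan-2-yl)phenyl]-2-methylcyclopropane-1,1-dicarboxylate | C=CC(C)(C)CC(=O)Cc1cc(C(C)C)c(OC)cc1[C@]2(C)CC2(C(=O)OC)C(=O)OC | intermediate
11 | 1,2,4-trioxolane (ozonide) of the vinyl group of 10 (not isolated) | O=C(CC(C)(C)C3OCOO3)Cc1cc(C(C)C)c(OC)cc1[C@]2(C)CC2(C(=O)OC)C(=O)OC | intermediate
12 | dimethyl (2S)-2-[2-(4,4-dimethyl-2,5-dioxopentyl)-5-methoxy-4-(propan-2-yl)phenyl]-2-methylcyclopropane-1,1-dicarboxylate | O=CC(C)(C)CC(=O)Cc1cc(C(C)C)c(OC)cc1[C@]2(C)CC2(C(=O)OC)C(=O)OC | intermediate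
13 | 2,3-seco intermediate with ring B closed and ring A open, shown as the neutral malonate (C5–H α, C10–methyl β; not isolated) | C1c2cc(C(C)C)c(OC)cc2[C@@](C)(CC(C(=O)OC)C(=O)OC)[C@@H](C1=O)C(C)(C)C=O | intermediate
14 | dimethyl 3β-hydroxy-12-methoxy-6-oxo-5α-abieta-8,11,13-triene-2,2-dicarboxylate (10β-methyl) | C1c2cc(C(C)C)c(OC)cc2[C@@]2(C)CC(C(=O)OC)(C(=O)OC)[C@H](O)C(C)(C)[C@@H]2C1=O | intermediate
15 | dimethyl 12-methoxy-3,6-dioxo-5α-abieta-8,11,13-triene-2,2-dicarboxylate | C1c2cc(C(C)C)c(OC)cc2[C@@]2(C)CC(C(=O)OC)(C(=O)OC)C(=O)C(C)(C)[C@@H]2C1=O | intermediate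
16 | 12-methoxy-5α-abieta-8,11,13-triene-3,6-dione (trans-fused, 10β-methyl) | C1c2cc(C(C)C)c(OC)cc2[C@@]2(C)CCC(=O)C(C)(C)[C@@H]2C1=O | intermediate
17 | 6-methoxy-3,4-dihydronaphthalen-1(2H)-one | O=C1CCCc2cc(OC)ccc12 | starting material
18 | 5-bromo-6-methoxy-3,4-dihydronaphthalen-1(2H)-one | O=C1CCCc2c(Br)c(OC)ccc12 | intermediate
19 | 6-methoxy-5-(propan-2-yl)-3,4-dihydronaphthalen-1(2H)-one | O=C1CCCc2c(C(C)C)c(OC)ccc12 | intermediate
20 | lithium enolate of 19 (not isolated) | [Li+].[O-]C1=CCCc2c(C(C)C)c(OC)ccc12 | intermediate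
21 | 6-methoxy-2-methyl-5-(propan-2-yl)-3,4-dihydronaphthalen-1(2H)-one (racemic) | O=C1C(C)CCc2c(C(C)C)c(OC)ccc12 | intermediate
22 | 6-methoxy-2-methyl-5-(propan-2-yl)naphthalen-1-ol | Cc1ccc2c(C(C)C)c(OC)ccc2c1O | intermediate
23 | 6-methoxy-2-methyl-5-(propan-2-yl)naphthalen-1-yl trifluoromethanesulfonate | Cc1ccc2c(C(C)C)c(OC)ccc2c1OS(=O)(=O)C(F)(F)F | intermediate
24 | 4-methylpent-1-en-3-ol (racemic) | C=CC(O)C(C)C | starting material
25 | 1-[6-methoxy-2-methyl-5-(propan-2-yl)naphthalen-1-yl]-4-methylpentan-3-one | Cc1ccc2c(C(C)C)c(OC)ccc2c1CCC(=O)C(C)C | intermediate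
26 | 2-{2-[6-methoxy-2-methyl-5-(propan-2-yl)naphthalen-1-yl]ethyl}-2-(propan-2-yl)-1,3-dioxolane | Cc1ccc2c(C(C)C)c(OC)ccc2c1CCC3(C(C)C)OCCO3 | intermediate
27 | 7-lithio derivative of 26 (not isolated) | Cc1ccc2c(C(C)C)c(OC)c([Li])cc2c1CCC3(C(C)C)OCCO3 | intermediate
28 | 2-{2-[7-bromo-6-methoxy-2-methyl-5-(propan-2-yl)naphthalen-1-yl]ethyl}-2-(propan-2-yl)-1,3-dioxolane | Cc1ccc2c(C(C)C)c(OC)c(Br)cc2c1CCC3(C(C)C)OCCO3 | intermediate
29 | 12-methoxy-7α-(3-methoxy-7-methyl-4-(propan-2-yl)-8-{2-[2-(propan-2-yl)-1,3-dioxolan-2-yl]ethyl}naphthalen-2-yl)-5α-abieta-8,11,13-triene-3,6-dione | Cc1ccc2c(C(C)C)c(OC)c(cc2c1CCC4(C(C)C)OCCO4)[C@H]1c2cc(C(C)C)c(OC)cc2[C@@]2(C)CCC(=O)C(C)(C)[C@@H]2C1=O | intermediate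
30 | 12-methoxy-7α-(aryl as in 29)-5α-abieta-8,11,13-triene-3β,6β-diol | Cc1ccc2c(C(C)C)c(OC)c(cc2c1CCC4(C(C)C)OCCO4)[C@H]1c2cc(C(C)C)c(OC)cc2[C@@]2(C)CC[C@H](O)C(C)(C)[C@@H]2[C@@H]1O | intermediate
31 | 7α-(3-hydroxy-7-methyl-4-(propan-2-yl)-8-{2-[2-(propan-2-yl)-1,3-dioxolan-2-yl]ethyl}naphthalen-2-yl)-5α-abieta-8,11,13-triene-3β,6β,12-triol | Cc1ccc2c(C(C)C)c(O)c(cc2c1CCC4(C(C)C)OCCO4)[C@H]1c2cc(C(C)C)c(O)cc2[C@@]2(C)CC[C@H](O)C(C)(C)[C@@H]2[C@@H]1O | intermediate
32 | 1,3-dioxolane ketal of the target (6α-O,7α-C cis-fused dihydronaphthofuran; 3β-OH; 12-OH) | Cc1ccc2c(C(C)C)c3c(cc2c1CCC4(C(C)C)OCCO4)[C@H]1c2cc(C(C)C)c(O)cc2[C@@]2(C)CC[C@H](O)C(C)(C)[C@@H]2[C@H]1O3 | intermediate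
33 | CNP0584944.1 | Cc1ccc2c(C(C)C)c3c(cc2c1CCC(=O)C(C)C)[C@H]1c2cc(C(C)C)c(O)cc2[C@@]2(C)CC[C@H](O)C(C)(C)[C@@H]2[C@H]1O3 | target

Total steps: 23. Longest linear sequence: 14 steps (steps 1–3, 5–10 and 19–23).

Steps most likely to fail

Step 8 (Proposed new method). What may go wrong: enolisation towards C7 followed by aldol condensation with the aldehyde, ionisation of the cyclopropane followed by proton loss, or intermolecular aldehyde–cyclopropane annulation may outrun attack of the C5 enol on C10. Fallback (known chemistry, bond formations decoupled), setting out from compound 10 and coming back at compound 14: with the aldehyde still masked as the vinyl group, Sc(OTf)3 in CH2Cl2 should effect only the homo-conjugate ring opening of the cyclopropane-1,1-diester by the ketone enol, giving the bicyclic alkenyl malonate F1. Ozonolysis (O3, then Me2S) then gives the keto aldehyde 13. Catalytic DBU in CH2Cl2 at 0 °C closes ring A by malonate aldol addition; the malonate is far more acidic than the ketone, so compound 14 results.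

Step 6. What may go wrong: insufficient facial discrimination on the twisted, ortho-substituted α-methylstyrene, or competing carbene transfer to the vinyl group; a low enantiomeric purity at C10 cannot be repaired later. Fallback, setting out from compound 9 and coming back at compound 10: Rh2(OAc)4-catalysed cyclopropanation with dimethyl diazomalonate gives the racemic cyclopropane diester F2. Its enantiomers are separated by preparative chromatography on a chiral stationary phase (amylose tris(3,5-dimethylphenylcarbamate)); the (S)-enantiomer is compound 10.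

Step 19. What may go wrong: slow coupling between two ortho-substituted partners, leading to hydrodebromination of the aryl bromide, arylation at C2 or aldol self-condensation of the diketone. Fallback by polarity reversal, setting out from compounds 16 and 28 and coming back at compound 29: the diketone is brominated at the benzylic α-carbon C7 with PhNMe3Br3 (THF, 0 °C) to give the α-bromo ketone F3. The bromide 28 is converted with t-BuLi (−78 °C) and ZnCl2 into the arylzinc chloride F4. Nickel-catalysed Negishi arylation of the α-bromo ketone (NiCl2·glyme, a pybox ligand, glyme/THF, −30 °C) then gives compound 29 after equilibration at C7.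

Further compounds
F1 | step 8 | ring-B-closed alkenyl malonate (vinyl analogue of 13; C5–H α, C10–methyl β) | C1c2cc(C(C)C)c(OC)cc2[C@@](C)(CC(C(=O)OC)C(=O)OC)[C@@H](C1=O)C(C)(C)C=C
F2 | step 6 | racemic dimethyl 2-[2-(4,4-dimethyl-2-oxohex-5-en-1-yl)-5-methoxy-4-(propan-2-yl)phenyl]-2-methylcyclopropane-1,1-dicarboxylate | C=CC(C)(C)CC(=O)Cc1cc(C(C)C)c(OC)cc1C2(C)CC2(C(=O)OC)C(=O)OC
F3 | step 19 | 7-bromo-12-methoxy-5α-abieta-8,11,13-triene-3,6-dione (C7 epimers) | BrC1c2cc(C(C)C)c(OC)cc2[C@@]2(C)CCC(=O)C(C)(C)[C@@H]2C1=O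
F4 | step 19 | arylzinc chloride derived from 28 | Cc1ccc2c(C(C)C)c(OC)c([Zn]Cl)cc2c1CCC3(C(C)C)OCCO3
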